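## Retrosynthetic overview

1. Labdane numbering is used: ring A = C1–C5 + C10, ring B = C5–C10, C18 = CH2OH on C4, C20 = CH3 on C10, side chain on C9. Late stage: the side-chain diene comes from a terminal alkyne and ethylene (enyne metathesis), the C8 OH/C9 H pair from a C8=C9 alkene (epoxidation, reductive opening), and the C6 acetate from a C6 acetyl group (Baeyer–Villiger).
2. Enabling feature: after these retro-steps ring B is a cyclohexene (C8=C9) with an acyl group on C6. That is the full retron of a Diels–Alder reaction between a C7=C8–C9=C10 diene and a C5=C6 enone, and C1–C4 of ring A form a four-carbon tether from C10 to C5.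
3. Key disconnection: C5–C10 and C6–C7 together, back to acyclic trienone 15. Rings A and B form in the same step (step 11), which sets C5, C6 and C10 relative to the one preset stereocentre C4.
4. Trienone 15: the C1–C10 bond comes from a B-alkyl Suzuki coupling of the alkene of 7 with E enol tosylate 11 (from ethyl acetoacetate); MeLi then converts the ester to a carbinol and the Weinreb amide to the methyl ketone, and dehydration gives the diene.
5. C4 (the only stereocentre set by asymmetric catalysis): Sharpless epoxidation of dienol 3, then 1,2-shift of the epoxy silyl ether to the quaternary β-siloxy aldehyde 6.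

Key step: step 11

Assumption: in step 4 the siloxymethyl group migrates anti to the breaking C–O bond (inversion at the tertiary carbon), the usual course of this rearrangement; D-(−)-tartrate in step 2 is chosen on that basis.

## Route

Step 1
Reactants: 1 pent-1-en-4-yne
Product: 3 (2E)-3-methylhexa-2,5-dien-1-ol, via alkenylalane 2 (not isolated)
Conditions: Me3Al (2 equiv), Cp2ZrCl2 (0.25 equiv), CH2Cl2, 0 °C to rt; volatiles removed; n-BuLi, THF, −78 °C; (CH2O)n, −78 °C to rt; aq. HCl
Reagents that add atoms: trimethylaluminium C[Al](C)C; formaldehyde (as paraformaldehyde) C=O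
Why: Negishi zirconium-catalysed carboalumination adds Me and Al syn across the terminal alkyne (Al at the terminus, the isolated alkene is left alone), and the derived alanate is hydroxymethylated with retention, which should give the E trisubstituted allylic alcohol.

Step 2
Reactants: 3 (2E)-3-methylhexa-2,5-dien-1-ol
Product: 4 [(2R,3R)-3-methyl-3-(prop-2-en-1-yl)oxiran-2-yl]methanol
Conditions: Ti(OiPr)4 (10 mol %), D-(−)-diethyl tartrate (12 mol %), t-BuOOH, 4 Å MS, CH2Cl2, −20 °C
Reagents that add atoms: tert-butyl hydroperoxide CC(C)(C)OO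
Why: Sharpless asymmetric epoxidation of an E 3,3-disubstituted allylic alcohol; D-(−)-tartrate should deliver oxygen to the face that gives the (2R,3R) epoxide (mirror image of the L-tartrate/geraniol case), and the isolated terminal alkene is inert to this titanium peroxide system.

Step 3
Reactants: 4 [(2R,3R)-3-methyl-3-(prop-2-en-1-yl)oxiran-2-yl]methanol
Product: 5 TBDPS ether of epoxy alcohol 4
Conditions: TBDPSCl, imidazole, DMF, 0 °C to rt
Reagents that add atoms: tert-butyl(chloro)diphenylsilane CC(C)(C)[Si](Cl)(c1ccccc1)c1ccccc1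
Why: Standard silylation of a primary alcohol; the bulky silyl ether is what step 4 needs and it stays on as the C18 protecting group.

Step 4
Reactants: 5 TBDPS ether of epoxy alcohol 4
Product: 6 (2R)-2-{[(tert-butyldiphenylsilyl)oxy]methyl}-2-methylpent-4-enal
Conditions: preformed MeAl(OC6H2-4-Br-2,6-tBu2)2 (2 equiv), CH2Cl2, −78 °C; aq. HCl
Reagents that add atoms: none
Why: Yamamoto rearrangement of an epoxy silyl ether (semipinacol-type 1,2-shift): the bulky aluminium Lewis acid ionises the tertiary C–O bond and the siloxymethyl group migrates anti to it, so the epoxide chirality should be transferred with inversion to the all-carbon quaternary centre (later C4) while the former C2 becomes the aldehyde (later C5).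

Step 5
Reactants: 6 (2R)-2-{[(tert-butyldiphenylsilyl)oxy]methyl}-2-methylpent-4-enal
Product: 7 (2E,4S)-Weinreb dienamide
Conditions: (EtO)2P(O)CH2C(O)N(OMe)Me, NaH, THF, 0 °C to rt
Reagents that add atoms: diethyl {2-[methoxy(methyl)amino]-2-oxoethyl}phosphonate CCOP(=O)(CC(=O)N(C)OC)OCC
Why: Horner–Wadsworth–Emmons olefination of a non-enolisable aldehyde should give the E enamide; the Weinreb amide is chosen because it survives step 8 and gives the methyl ketone with MeLi in step 9.

Step 6
Reactants: 8 ethyl acetoacetate (1.5 equiv); 9 (4-bromobut-1-yn-1-yl)trimethylsilane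
Product: 10 ethyl 2-acetyl-6-(trimethylsilyl)hex-5-ynoate (racemic)
Conditions: NaH, NaI (cat.), THF/DMF, 0 to 60 °C
Reagents that add atoms: none
Why: C-alkylation of the sodium enolate of a β-keto ester with a primary bromide under iodide catalysis; the excess of 8 limits dialkylation and the silyl cap keeps the alkyne inert in the later coupling.

Step 7
Reactants: 10 ethyl 2-acetyl-6-(trimethylsilyl)hex-5-ynoate
Product: 11 ethyl (2E)-3-(tosyloxy)-2-[4-(trimethylsilyl)but-3-yn-1-yl]but-2-enoate
Conditions: TsCl, N-methylimidazole, Et3N, CH2Cl2, 0 °C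
Reagents that add atoms: 4-methylbenzenesulfonyl chloride Cc1ccc(cc1)S(Cl)(=O)=O
Why: Amine-mediated, non-chelating O-sulfonylation of an α-substituted β-keto ester should give the E enol tosylate (tosyloxy trans to the ester), the geometry that later places the tether trans to C8 in the diene.

Step 8
Reactants: 7 (2E,4S)-Weinreb dienamide; 11 E enol tosylate
Product: 13 ethyl (2E,7S,8E)-7-{[(tert-butyldiphenylsilyl)oxy]methyl}-10-[methoxy(methyl)amino]-3,7-dimethyl-10-oxo-2-[4-(trimethylsilyl)but-3-yn-1-yl]deca-2,8-dienoate, via alkylborane 12 (not isolated)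
Conditions: 9-BBN (1.2 equiv), THF, 0 °C to rt; then 11, Pd(OAc)2 (5 mol %), SPhos (10 mol %), K3PO4 (3 M aq.), THF, 40 °C
Reagents that add atoms: none
Why: Anti-Markovnikov hydroboration of the monosubstituted alkene (the conjugated, neopentyl-flanked enamide alkene is inert to 9-BBN) followed by B-alkyl Suzuki–Miyaura coupling with the activated enol tosylate, which should proceed with retention of alkene geometry and forms the C1–C10 bond.

Step 9
Reactants: 13 coupled ester–Weinreb amide
Product: 14 (3E,5S,9E)-5-{[(tert-butyldiphenylsilyl)oxy]methyl}-11-hydroxy-5,9,11-trimethyl-10-[4-(trimethylsilyl)but-3-yn-1-yl]dodeca-3,9-dien-2-one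
Conditions: MeLi (5 equiv), THF/Et2O, −78 to −20 °C; then H2O
Reagents that add atoms: methyllithium [Li]C
Why: Organolithium 1,2-addition: the Weinreb amide forms a stable chelated tetrahedral intermediate that gives the methyl ketone only on work-up, while the ester takes up two methyl groups to give the tertiary allylic alcohol, so one operation should create both the acetyl group of the dienophile and the carbinol precursor of the diene.

Step 10
Reactants: 14 hydroxy dienone
Product: 15 (3E,5S,9E)-5-{[(tert-butyldiphenylsilyl)oxy]methyl}-5,9,11-trimethyl-10-[4-(trimethylsilyl)but-3-yn-1-yl]dodeca-3,9,11-trien-2-one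
Conditions: Burgess reagent (methyl N-(triethylammoniosulfonyl)carbamate), toluene, 50 °C
Reagents that add atoms: none
Why: Burgess dehydration (syn elimination through the sulfamate ester) can only take a hydrogen from one of the two carbinol methyl groups, which should give the isopropenyl group and hence the C7=C8–C9=C10 diene without touching the enone.

Step 11
Reactants: 15 trienone
Product: 16 1-[(1R,4aR,8S,8aS)-8-{[(tert-butyldiphenylsilyl)oxy]methyl}-3,4a,8-trimethyl-4-[4-(trimethylsilyl)but-3-yn-1-yl]-1,2,4a,5,6,7,8,8a-octahydronaphthalen-1-yl]ethan-1-one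
Conditions: Me2AlCl (1.5 equiv), CH2Cl2 (0.01 M), −78 to −20 °C; then 1 M HCl
Reagents that add atoms: none
Why: Lewis-acid-promoted type 1 intramolecular Diels–Alder reaction: Me2AlCl binds the ketone and the C5=C6 enone adds suprafacially to the s-cis C7=C8–C9=C10 diene in a concerted but asynchronous [4+2] cycloaddition in which the C5–C10 bond runs ahead of the C6–C7 bond; the closest precedent is the Me2AlCl- or EtAlCl2-promoted cyclisation of terminally activated deca-1,3,9-triene-type ketones and esters to trans-fused octalins. Ring B (C5–C10) is closed as the cyclohexene of the [4+2] event, and ring A (C1–C5, C10) is closed at the same time by the C5–C10 bond as the fused six-membered tether ring, with the C1–C4 chain in a chair-like arrangement. C10 (quaternary) and C5 are set by the E geometry of the C9=C10 bond (tether anti to C8, methyl inside) together with the endo position of the aluminium-bound acetyl group, which should give the trans ring fusion; C6 follows from the E geometry of the dienophile, which keeps the acetyl group trans to C4 and so equatorial and cis to H5 (also the thermodynamically preferred, epimerisable position). The absolute sense is relayed from C4: in the chair-like tether the methyl group should take the axial site that faces the incoming C10 methyl, while the larger, inductively withdrawing silyloxymethyl group takes the equatorial site anti to the forming C5–C10 bond. The step needs endo selectivity and π-facial selectivity with respect to C4; the first is secured by the Lewis-acid-complexed E enone, the second only by the size difference at C4 (a modest preference is expected, with the minor diastereomer to be separated), and the low temperature avoids the [1,5]-hydrogen shift open to a diene with an inside methyl group.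

Step 12
Reactants: 16 octalin methyl ketone
Product: 18 8,9-epoxy 6-acetate (oxirane on the face anti to the C10 methyl), via epoxy ketone 17 (not isolated)
Conditions: mCPBA (4 equiv), NaHCO3, CH2Cl2, 0 °C to rt
Reagents that add atoms: 3-chloroperoxybenzoic acid OOC(=O)c1cccc(Cl)c1
Why: Prilezhaev epoxidation of the electron-rich tetrasubstituted C8=C9 alkene from the face anti to the angular methyl group, followed in the same flask by Baeyer–Villiger oxidation of the methyl ketone, in which the secondary C6 migrates with retention and should give the acetate of the target directly; the buffer protects the epoxide.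

Step 13
Reactants: 18 epoxy acetate
Product: 19 (1R,3S,4S,4aR,8S,8aS)-8-{[(tert-butyldiphenylsilyl)oxy]methyl}-3-hydroxy-3,4a,8-trimethyl-4-[4-(trimethylsilyl)but-3-yn-1-yl]decahydronaphthalen-1-yl acetate
Conditions: Cp2TiCl2 (0.3 equiv), Mn dust, 2,4,6-collidine hydrochloride, 1,4-cyclohexadiene, THF, rt
Reagents that add atoms: none
Why: Nugent–RajanBabu/Gansäuer reductive epoxide opening by Cp2TiCl (trivalent titanium, formed from Cp2TiCl2 and Mn): homolysis of the more hindered C9–O bond should leave the oxygen on C8 with its configuration intact and give a tertiary C9 radical, which takes a hydrogen atom from 1,4-cyclohexadiene on the face anti to the two flanking axial methyl groups (C8 and C10), so that the side chain ends up equatorial.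

Step 14
Reactants: 19 hydroxy acetate
Product: 20 (1R,3S,4S,4aR,8S,8aS)-4-(but-3-yn-1-yl)-3-hydroxy-8-(hydroxymethyl)-3,4a,8-trimethyldecahydronaphthalen-1-yl acetate
Conditions: Bu4NF, AcOH (1:1), THF, rt to 40 °C
Reagents that add atoms: none
Why: Fluoride-mediated desilylation should remove the silyl ether and the alkynylsilane in one operation, the acetic acid buffer suppressing acetyl migration from O6 to the nearby O18.

Step 15
Reactants: 20 diol alkyne
Product: 21 (1R,3S,4S,4aR,8S,8aS)-3-hydroxy-8-(hydroxymethyl)-3,4a,8-trimethyl-4-(3-methylidenepent-4-en-1-yl)decahydronaphthalen-1-yl acetate (target)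
Conditions: ethylene (1 atm), second-generation Grubbs catalyst (H2IMes)(PCy3)Cl2Ru=CHPh (10 mol %), CH2Cl2, rt
Reagents that add atoms: ethylene C=C
Why: Ruthenium-carbene-catalysed enyne cross-metathesis of a terminal alkyne with ethylene should give the 2-substituted buta-1,3-diene directly; free hydroxyl groups and the acetate are tolerated and no other alkene is present.

## Compound list

1 | pent-1-en-4-yne | C=CCC#C | starting material
2 | (E)-dimethyl(2-methylpenta-1,4-dien-1-yl)alane | C=CC/C(C)=C/[Al](C)C | intermediate (not isolated)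
3 | (2E)-3-methylhexa-2,5-dien-1-ol | C=CC/C(C)=C/CO | intermediate
4 | [(2R,3R)-3-methyl-3-(prop-2-en-1-yl)oxiran-2-yl]methanol | C=CC[C@@]1(C)O[C@@H]1CO | intermediate
5 | tert-butyl{[(2R,3R)-3-methyl-3-(prop-2-en-1-yl)oxiran-2-yl]methoxy}diphenylsilane | C=CC[C@@]1(C)O[C@@H]1CO[Si](c1ccccc1)(c1ccccc1)C(C)(C)C | intermediate
6 | (2R)-2-{[(tert-butyldiphenylsilyl)oxy]methyl}-2-methylpent-4-enal | C=CC[C@](C)(CO[Si](c1ccccc1)(c1ccccc1)C(C)(C)C)C=O | intermediate
7 | (2E,4S)-4-{[(tert-butyldiphenylsilyl)oxy]methyl}-N-methoxy-N,4-dimethylhepta-2,6-dienamide | C=CC[C@](C)(CO[Si](c1ccccc1)(c1ccccc1)C(C)(C)C)/C=C/C(=O)N(C)OC | intermediate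
8 | ethyl acetoacetate (ethyl 3-oxobutanoate) | CCOC(=O)CC(C)=O | starting material
9 | (4-bromobut-1-yn-1-yl)trimethylsilane | C[Si](C)(C)C#CCCBr | starting material
10 | ethyl 2-acetyl-6-(trimethylsilyl)hex-5-ynoate (racemic) | CCOC(=O)C(CCC#C[Si](C)(C)C)C(C)=O | intermediate
11 | ethyl (2E)-3-{[(4-methylphenyl)sulfonyl]oxy}-2-[4-(trimethylsilyl)but-3-yn-1-yl]but-2-enoate | CCOC(=O)/C(CCC#C[Si](C)(C)C)=C(/OS(=O)(=O)c1ccc(C)cc1)C | intermediate
12 | (2E,4S)-7-(9-borabicyclo[3.3.1]nonan-9-yl)-4-{[(tert-butyldiphenylsilyl)oxy]methyl}-N-methoxy-N,4-dimethylhept-2-enamide | B1(C2CCCC1CCC2)CCC[C@](C)(CO[Si](c1ccccc1)(c1ccccc1)C(C)(C)C)/C=C/C(=O)N(C)OC | intermediate (not isolated)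
13 | ethyl (2E,7S,8E)-7-{[(tert-butyldiphenylsilyl)oxy]methyl}-10-[methoxy(methyl)amino]-3,7-dimethyl-10-oxo-2-[4-(trimethylsilyl)but-3-yn-1-yl]deca-2,8-dienoate | CCOC(=O)/C(CCC#C[Si](C)(C)C)=C(/CCC[C@](C)(CO[Si](c1ccccc1)(c1ccccc1)C(C)(C)C)/C=C/C(=O)N(C)OC)C | intermediate
14 | (3E,5S,9E)-5-{[(tert-butyldiphenylsilyl)oxy]methyl}-11-hydroxy-5,9,11-trimethyl-10-[4-(trimethylsilyl)but-3-yn-1-yl]dodeca-3,9-dien-2-one | CC(C)(O)/C(CCC#C[Si](C)(C)C)=C(/CCC[C@](C)(CO[Si](c1ccccc1)(c1ccccc1)C(C)(C)C)/C=C/C(C)=O)C | intermediate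
15 | (3E,5S,9E)-5-{[(tert-butyldiphenylsilyl)oxy]methyl}-5,9,11-trimethyl-10-[4-(trimethylsilyl)but-3-yn-1-yl]dodeca-3,9,11-trien-2-one | C=C(C)/C(CCC#C[Si](C)(C)C)=C(/CCC[C@](C)(CO[Si](c1ccccc1)(c1ccccc1)C(C)(C)C)/C=C/C(C)=O)C | intermediate
16 | 1-[(1R,4aR,8S,8aS)-8-{[(tert-butyldiphenylsilyl)oxy]methyl}-3,4a,8-trimethyl-4-[4-(trimethylsilyl)but-3-yn-1-yl]-1,2,4a,5,6,7,8,8a-octahydronaphthalen-1-yl]ethan-1-one | C[Si](C)(C)C#CCCC=1[C@]2(C)CCC[C@](C)(CO[Si](c3ccccc3)(c3ccccc3)C(C)(C)C)[C@H]2[C@H](C(C)=O)CC=1C | intermediate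
17 | epoxy ketone: 8,9-epoxide of 16 (labdane numbering, 8S,9R; oxirane on the face anti to the C10 methyl; 6-acetyl kept) | C[Si](C)(C)C#CCC[C@@]1(O3)[C@]2(C)CCC[C@](C)(CO[Si](c4ccccc4)(c4ccccc4)C(C)(C)C)[C@H]2[C@H](C(C)=O)C[C@@]13C | intermediate (not isolated)
18 | epoxy acetate: as 17 with the 6-acetyl group replaced by 6-acetoxy, same configuration at C6 | C[Si](C)(C)C#CCC[C@@]1(O3)[C@]2(C)CCC[C@](C)(CO[Si](c4ccccc4)(c4ccccc4)C(C)(C)C)[C@H]2[C@H](OC(C)=O)C[C@@]13C | intermediate
19 | (1R,3S,4S,4aR,8S,8aS)-8-{[(tert-butyldiphenylsilyl)oxy]methyl}-3-hydroxy-3,4a,8-trimethyl-4-[4-(trimethylsilyl)but-3-yn-1-yl]decahydronaphthalen-1-yl acetate | C[Si](C)(C)C#CCC[C@H]1[C@]2(C)CCC[C@](C)(CO[Si](c3ccccc3)(c3ccccc3)C(C)(C)C)[C@H]2[C@H](OC(C)=O)C[C@]1(C)O | intermediate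
20 | (1R,3S,4S,4aR,8S,8aS)-4-(but-3-yn-1-yl)-3-hydroxy-8-(hydroxymethyl)-3,4a,8-trimethyldecahydronaphthalen-1-yl acetate | C#CCC[C@H]1[C@]2(C)CCC[C@](C)(CO)[C@H]2[C@H](OC(C)=O)C[C@]1(C)O | intermediate
21 | (1R,3S,4S,4aR,8S,8aS)-3-hydroxy-8-(hydroxymethyl)-3,4a,8-trimethyl-4-(3-methylidenepent-4-en-1-yl)decahydronaphthalen-1-yl acetate | C=CC(=C)CC[C@H]1[C@]2(C)CCC[C@](C)(CO)[C@H]2[C@H](OC(C)=O)C[C@]1(C)O | target

## Step count and risks

Total steps: 15. Longest linear sequence: 13 (steps 1–5 and 8–15); steps 6 and 7 make tosylate 11.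

**Risk 1, step 11.** What may go wrong: too little π-facial discrimination by the C4 centre (methyl against silyloxymethyl), competing exo cycloaddition to the cis-fused octalin, or Lewis-acid-induced isomerisation of the diene before it cyclises. Fallback, auxiliary control in place of substrate control, setting out from aldehyde 6 and coming back at ketone 16: 6 is protected (HC(OMe)3, PPTS, MeOH) as the dimethyl acetal F1. Hydroboration and Suzuki coupling with 11 as in step 8 gives the acetal ester F2. MeLi gives the acetal carbinol F3, and Burgess dehydration gives the diene acetal F4. Hydrolysis (PPTS, acetone/water) frees the diene aldehyde F5. Masamune–Roush olefination (LiCl, iPr2NEt, MeCN) with diethyl {2-[(4R)-4-benzyl-2-oxo-1,3-oxazolidin-3-yl]-2-oxoethyl}phosphonate gives the trienimide F6. Its Me2AlCl-promoted Evans intramolecular Diels–Alder reaction (CH2Cl2, −30 °C) should give the cycloadduct imide F7, because the benzyl group of the chelated imide shields one dienophile face and the cationic chelate is both more reactive and more endo-selective than the ketone complex. LiOH/H2O2 then gives the acid F8, and excess MeLi converts the lithium carboxylate to methyl ketone 16.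

**Risk 2, step 13.** What may go wrong: homolysis of the C8–O instead of the C9–O bond (leading to the 9-ol), or loss of oxygen back to the alkene after a second electron transfer. Fallback, syn hydration by hydroboration in place of epoxide reduction, setting out from ketone 16 and coming back at 19: Baeyer–Villiger oxidation with Me3SiOOSiMe3 and catalytic TMSOTf (which spares the alkene) gives the acetoxy alkene F9. Co2(CO)8 masks the alkyne as the hexacarbonyldicobalt complex F10. BH3·THF then NaBO3 should put boron on the less hindered C8 and hydrogen on C9, both from the face anti to the angular methyl, giving the hydroxy complex F11. Ce(NH4)2(NO3)6 in acetone releases the alkyne and gives 19.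

**Risk 3, step 8.** What may go wrong: slow transmetalation and β-hydride elimination at the hindered tetrasubstituted enol tosylate, or erosion of its geometry under the basic aqueous conditions. Fallback, an organozinc route, setting out from 7 and coming back at 13: hydroboration of 7 with 9-BBN and oxidation with NaBO3 gives the primary alcohol F12. I2, PPh3 and imidazole give the iodide F13. Zinc insertion (Zn dust, LiCl, THF) gives the alkylzinc iodide F14. Negishi coupling with 11 (Pd2(dba)3, SPhos, THF, rt, anhydrous and base-free) should give 13 with retention of geometry.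

## Further compounds

F1 | step 11 | tert-butyl{[(2R)-2-(dimethoxymethyl)-2-methylpent-4-en-1-yl]oxy}diphenylsilane | C=CC[C@](C)(CO[Si](c1ccccc1)(c1ccccc1)C(C)(C)C)C(OC)OC
F2 | step 11 | ethyl (2E,7R)-7-{[(tert-butyldiphenylsilyl)oxy]methyl}-8,8-dimethoxy-3,7-dimethyl-2-[4-(trimethylsilyl)but-3-yn-1-yl]oct-2-enoate | CCOC(=O)/C(CCC#C[Si](C)(C)C)=C(/CCC[C@](C)(CO[Si](c1ccccc1)(c1ccccc1)C(C)(C)C)C(OC)OC)C
F3 | step 11 | (3E,7R)-7-{[(tert-butyldiphenylsilyl)oxy]methyl}-8,8-dimethoxy-2,4,7-trimethyl-3-[4-(trimethylsilyl)but-3-yn-1-yl]oct-3-en-2-ol | CC(C)(O)/C(CCC#C[Si](C)(C)C)=C(/CCC[C@](C)(CO[Si](c1ccccc1)(c1ccccc1)C(C)(C)C)C(OC)OC)C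
F4 | step 11 | tert-butyl{[(2R,6E)-2-(dimethoxymethyl)-2,6,8-trimethyl-7-[4-(trimethylsilyl)but-3-yn-1-yl]nona-6,8-dien-1-yl]oxy}diphenylsilane | C=C(C)/C(CCC#C[Si](C)(C)C)=C(/CCC[C@](C)(CO[Si](c1ccccc1)(c1ccccc1)C(C)(C)C)C(OC)OC)C
F5 | step 11 | (2R,6E)-2-{[(tert-butyldiphenylsilyl)oxy]methyl}-2,6,8-trimethyl-7-[4-(trimethylsilyl)but-3-yn-1-yl]nona-6,8-dienal | C=C(C)/C(CCC#C[Si](C)(C)C)=C(/CCC[C@](C)(CO[Si](c1ccccc1)(c1ccccc1)C(C)(C)C)C=O)C
F6 | step 11 | (4R)-4-benzyl-3-[(2E,4S,8E)-4-{[(tert-butyldiphenylsilyl)oxy]methyl}-4,8,10-trimethyl-9-[4-(trimethylsilyl)but-3-yn-1-yl]undeca-2,8,10-trienoyl]-1,3-oxazolidin-2-one | C=C(C)/C(CCC#C[Si](C)(C)C)=C(/CCC[C@](C)(CO[Si](c1ccccc1)(c1ccccc1)C(C)(C)C)/C=C/C(=O)N1C(=O)OC[C@H]1Cc1ccccc1)C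
F7 | step 11 | (4R)-4-benzyl-3-{[(1R,4aR,8S,8aS)-8-{[(tert-butyldiphenylsilyl)oxy]methyl}-3,4a,8-trimethyl-4-[4-(trimethylsilyl)but-3-yn-1-yl]-1,2,4a,5,6,7,8,8a-octahydronaphthalen-1-yl]carbonyl}-1,3-oxazolidin-2-one | C[Si](C)(C)C#CCCC=1[C@]2(C)CCC[C@](C)(CO[Si](c3ccccc3)(c3ccccc3)C(C)(C)C)[C@H]2[C@H](C(=O)N3C(=O)OC[C@H]3Cc3ccccc3)CC=1C
F8 | step 11 | (1R,4aR,8S,8aS)-8-{[(tert-butyldiphenylsilyl)oxy]methyl}-3,4a,8-trimethyl-4-[4-(trimethylsilyl)but-3-yn-1-yl]-1,2,4a,5,6,7,8,8a-octahydronaphthalene-1-carboxylic acid | C[Si](C)(C)C#CCCC=1[C@]2(C)CCC[C@](C)(CO[Si](c3ccccc3)(c3ccccc3)C(C)(C)C)[C@H]2[C@H](C(=O)O)CC=1C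
F9 | step 13 | (1R,4aR,8S,8aS)-8-{[(tert-butyldiphenylsilyl)oxy]methyl}-3,4a,8-trimethyl-4-[4-(trimethylsilyl)but-3-yn-1-yl]-1,2,4a,5,6,7,8,8a-octahydronaphthalen-1-yl acetate | C[Si](C)(C)C#CCCC=1[C@]2(C)CCC[C@](C)(CO[Si](c3ccccc3)(c3ccccc3)C(C)(C)C)[C@H]2[C@H](OC(C)=O)CC=1C
F10 | step 13 | hexacarbonyldicobalt complex of the alkyne of F9 | C[Si](C)(C)C12[Co]3(=C=O)(=C=O)(=C=O)[Co]1(=C=O)(=C=O)(=C=O)C23CCC=4[C@]5(C)CCC[C@](C)(CO[Si](c6ccccc6)(c6ccccc6)C(C)(C)C)[C@H]5[C@H](OC(C)=O)CC=4C
F11 | step 13 | hexacarbonyldicobalt complex of the alkyne of 19 | C[Si](C)(C)C12[Co]3(=C=O)(=C=O)(=C=O)[Co]1(=C=O)(=C=O)(=C=O)C23CC[C@H]4[C@]5(C)CCC[C@](C)(CO[Si](c6ccccc6)(c6ccccc6)C(C)(C)C)[C@H]5[C@H](OC(C)=O)C[C@]4(C)O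
F12 | step 8 | (2E,4S)-4-{[(tert-butyldiphenylsilyl)oxy]methyl}-7-hydroxy-N-methoxy-N,4-dimethylhept-2-enamide | OCCC[C@](C)(CO[Si](c1ccccc1)(c1ccccc1)C(C)(C)C)/C=C/C(=O)N(C)OC
F13 | step 8 | (2E,4S)-4-{[(tert-butyldiphenylsilyl)oxy]methyl}-7-iodo-N-methoxy-N,4-dimethylhept-2-enamide | ICCC[C@](C)(CO[Si](c1ccccc1)(c1ccccc1)C(C)(C)C)/C=C/C(=O)N(C)OC
F14 | step 8 | alkylzinc iodide formed from F13 by zinc insertion into the C–I bond | I[Zn]CCC[C@](C)(CO[Si](c1ccccc1)(c1ccccc1)C(C)(C)C)/C=C/C(=O)N(C)OC
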